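**Plan**

1. The last cuts are the four O-benzyl bonds (hydrogenolysis) and the two C3–H/C4–H pairs, which lead back to a bis(isoflav-3-ene).
2. The key cut is made twice: C4–C4a and O1–C2 of each pyran ring. Each ring A is a resorcinol unit in which C4a lies ortho to the oxygen on C8a and para to the oxygen on C7, and C4–C3–C2 is the three-carbon chain of an acrolein carrying ring B on C3. This leaves 3-(benzyloxy)phenol (one hydroxyl to template, one masked) and a bis(2-arylacrolein).
3. The two enal units go back by methylenation and one-carbon homologation to a diaryl ether dialdehyde. That is cut at the ring B–O–ring B bond into a phenol and the boronic acid made from the same phenol, itself derived from 2,3,4-trihydroxybenzaldehyde.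
4. Forward order: ring B phenol (steps 1–3), its boronic acid (4–6), diaryl ether (7), enal side chains (8–10), both pyran rings in one operation (11), alkene reduction and debenzylation (12–13).
5. The two C3 centres (both R) are the only stereocentres; they are set together in step 12 by a chiral iridium P,N catalyst.

Key step: step 11

Assumption: the (S)-configured phosphinooxazoline ligand is taken to deliver hydrogen to the alkene face that gives 3R; if a trial run shows the opposite sense, the (R)-ligand is used with no other change.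
Numbering: O1, C2, C3, C4, C4a, C5–C8, C8a for each chroman; primed numbers for ring B.

**Route**

Step 1
Reactants: 1 2,3,4-trihydroxybenzaldehyde
Product: 2 4-(allyloxy)-2,3-dihydroxybenzaldehyde
Conditions: allyl bromide (1.05 equiv), NaHCO3 (1.5 equiv), NaI (cat.), DMF, 40 °C, N2
Reagents that add atoms: allyl bromide, C=CCBr
Why: Williamson etherification in which hydrogen carbonate ionises only the 4-OH (para to the formyl group, the most acidic of the three), while the 2-OH is held in a hydrogen bond to the carbonyl, so the allyl group should go on O4.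

Step 2
Reactants: 2 4-(allyloxy)-2,3-dihydroxybenzaldehyde
Product: 4 4-(allyloxy)-3-(benzyloxy)-2-methoxybenzaldehyde, via 3-O-benzyl phenol 3 (not isolated)
Conditions: NaH (2.05 equiv), DMSO, 20 °C; BnBr (1.0 equiv); then MeI (1.5 equiv), 20 °C
Reagents that add atoms: benzyl bromide, BrCc1ccccc1; iodomethane, CI
Why: Williamson etherification of the dianion, in which O3 is the only phenoxide neither conjugated with nor chelated to the formyl group and so should take the single equivalent of benzyl bromide, after which the remaining 2-phenoxide is methylated in the same flask.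

Step 3
Reactants: 4 4-(allyloxy)-3-(benzyloxy)-2-methoxybenzaldehyde
Product: 5 3-(benzyloxy)-4-hydroxy-2-methoxybenzaldehyde
Conditions: Pd(PPh3)4 (3 mol%), morpholine (3 equiv), THF, 20 °C
Reagents that add atoms: none
Why: Tsuji–Trost deallylation, in which zerovalent palladium ionises the allyl aryl ether to a π-allyl complex and the stabilised phenoxide and morpholine traps the allyl group, leaving the benzyl and methyl ethers and the aldehyde untouched.

Step 4
Reactants: 5 3-(benzyloxy)-4-hydroxy-2-methoxybenzaldehyde
Product: 6 2-(benzyloxy)-4-formyl-3-methoxyphenyl trifluoromethanesulfonate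
Conditions: Tf2O (1.2 equiv), pyridine, CH2Cl2, 0 °C
Reagents that add atoms: trifluoromethanesulfonic anhydride, O=S(=O)(OS(=O)(=O)C(F)(F)F)C(F)(F)F
Why: O-sulfonylation of the acidic phenol gives the aryl triflate that serves as the electrophile for borylation.

Step 5
Reactants: 6 2-(benzyloxy)-4-formyl-3-methoxyphenyl trifluoromethanesulfonate
Product: 7 3-(benzyloxy)-2-methoxy-4-(4,4,5,5-tetramethyl-1,3,2-dioxaborolan-2-yl)benzaldehyde
Conditions: B2pin2 (1.2 equiv), PdCl2(dppf) (3 mol%), KOAc (3 equiv), 1,4-dioxane, 80 °C
Reagents that add atoms: bis(pinacolato)diboron, CC1(C)OB(OC1(C)C)B1OC(C)(C)C(C)(C)O1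
Why: Miyaura borylation (oxidative addition of zerovalent palladium into the electron-poor aryl triflate, acetate-assisted transmetalation with the diboron, reductive elimination), a reaction that tolerates aryl aldehydes and ortho ethers.

Step 6
Reactants: 7 3-(benzyloxy)-2-methoxy-4-(4,4,5,5-tetramethyl-1,3,2-dioxaborolan-2-yl)benzaldehyde
Product: 8 [2-(benzyloxy)-4-formyl-3-methoxyphenyl]boronic acid
Conditions: NaIO4 (3 equiv), NH4OAc (3 equiv), acetone/H2O 1:1, 20 °C
Reagents that add atoms: water, O
Why: Periodate cleaves the pinacol released in the hydrolysis equilibrium, which should drive the boronate to the free boronic acid under conditions that leave aldehyde and ethers alone.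

Step 7
Reactants: 5 3-(benzyloxy)-4-hydroxy-2-methoxybenzaldehyde; 8 [2-(benzyloxy)-4-formyl-3-methoxyphenyl]boronic acid
Product: 9 4,4'-oxybis[3-(benzyloxy)-2-methoxybenzaldehyde]
Conditions: 8 (2 equiv), Cu(OAc)2 (1.0 equiv, reoxidised by air), pyridine (5 equiv), 4 Å molecular sieves, CH2Cl2, air, 20 °C
Reagents that add atoms: none
Why: Chan–Lam coupling (transmetalation of the arylboronic acid to the divalent copper phenoxide, oxidation by air, C–O reductive elimination from trivalent copper) should give the diaryl ether at room temperature despite the ortho-alkoxy groups and the aldehydes, and the only phenol that oxidative deboronation of 8 can give is 5 itself, so that side reaction feeds the coupling.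

Step 8
Reactants: 9 4,4'-oxybis[3-(benzyloxy)-2-methoxybenzaldehyde]
Product: 10 bis[2-(benzyloxy)-3-methoxy-4-(2-methoxyethenyl)phenyl] ether (E/Z mixture)
Conditions: MeOCH2PPh3Cl (3 equiv), KOtBu (3 equiv), THF, 0 °C to 20 °C
Reagents that add atoms: (methoxymethyl)triphenylphosphonium chloride, COC[P+](c1ccccc1)(c1ccccc1)c1ccccc1.[Cl-]
Why: Double Wittig reaction of the non-enolisable dialdehyde with methoxymethylenetriphenylphosphorane gives the bis(enol ether), whose E/Z composition does not matter because both isomers hydrolyse to the same aldehyde.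

Step 9
Reactants: 10 bis[2-(benzyloxy)-3-methoxy-4-(2-methoxyethenyl)phenyl] ether
Product: 11 bis[2-(benzyloxy)-3-methoxy-4-(2-oxoethyl)phenyl] ether
Conditions: 2 M aq. HCl, THF, 45 °C; crude product used at once
Reagents that add atoms: water, O
Why: Acid-catalysed enol ether hydrolysis (C-protonation, hemiacetal, loss of methanol) unmasks the homologated aldehydes, and benzyl, methyl and diaryl ethers are stable to dilute acid.

Step 10
Reactants: 11 bis[2-(benzyloxy)-3-methoxy-4-(2-oxoethyl)phenyl] ether
Product: 13 bis[2-(benzyloxy)-3-methoxy-4-(3-oxoprop-1-en-2-yl)phenyl] ether, via bis(Mannich base) 12 (not isolated)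
Conditions: Me2N=CH2 I (2.6 equiv), Et3N (3 equiv), CH2Cl2, 20 °C
Reagents that add atoms: dimethylmethylideneammonium iodide (Eschenmoser's salt), C=[N+](C)C.[I-]
Why: Mannich α-methylenation, in which the enol of each arylacetaldehyde adds to the iminium salt and the β-dimethylamino aldehyde, whose α-hydrogen is both benzylic and α to the carbonyl, loses dimethylamine by E1cB elimination to give the 2-arylacrolein.

Step 11
Reactants: 13 bis[2-(benzyloxy)-3-methoxy-4-(3-oxoprop-1-en-2-yl)phenyl] ether; 14 3-(benzyloxy)phenol
Product: 18 bis[2-(benzyloxy)-4-(7-(benzyloxy)-2H-chromen-3-yl)-3-methoxyphenyl] ether, via aryl phenylboronate 15 (not isolated), via bis(benzodioxaborin) 16 (not isolated), via bis(o-quinone methide) 17 (not isolated)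
Conditions: 14 (3 equiv), PhB(OH)2 (3 equiv), EtCO2H (0.5 equiv), toluene, reflux, Dean–Stark; 13 added slowly
Reagents that add atoms: none
Why: Phenol 14 and PhB(OH)2 condense to the aryl phenylboronate 15, whose boron binds each formyl oxygen and delivers the ring carbon ortho to the boronate oxygen to the carbonyl carbon through a six-membered transition state, so C4–C4a forms by 1,2-addition and the adduct is held as the 4H-1,3,2-benzodioxaborin 16. On further heating with acid, 16 loses phenylboroxine in a retro-hetero-Diels–Alder step and gives the o-quinone methide 17, a 1-oxatriene (O=C8a–C4a=C4–C3=C2). Each pyran ring then closes by thermal disrotatory oxa-6π electrocyclisation, which forms O1–C2 and restores the aromaticity of ring A. The closest known reaction is the phenylboronic acid-mediated condensation of 3-alkoxyphenols with α,β-unsaturated aldehydes to 2H-chromenes, applied here twice in one molecule to an α-aryl enal. No stereocentre is created. The step needs 1,2- over 1,4-attack on the enal (the boron tether reaches only the carbonyl carbon), attack at C6 and not C2 of the phenol (C2 sits between two oxygens, C6 is para to the benzyloxy group) and one annulation per phenol (14 has a single free hydroxyl and is used in excess so that both enals are captured before they can dimerise).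

Step 12
Reactants: 18 bis[2-(benzyloxy)-4-(7-(benzyloxy)-2H-chromen-3-yl)-3-methoxyphenyl] ether
Product: 19 bis{2-(benzyloxy)-4-[(3R)-7-(benzyloxy)chroman-3-yl]-3-methoxyphenyl} ether
Conditions: H2 (50 bar), [Ir(cod)((S)-tBu-PHOX)][B(C6H3-3,5-(CF3)2)4] (2 mol%), CH2Cl2, 20 °C
Reagents that add atoms: none
Why: Iridium-catalysed asymmetric hydrogenation of a trisubstituted aryl alkene with a chiral P,N ligand ((S)-tBu-PHOX = (S)-4-tert-butyl-2-[2-(diphenylphosphino)phenyl]-4,5-dihydrooxazole), in which each C3=C4 bond is reduced independently and the ligand decides which face of C3 receives hydrogen, so both centres should be R, with the meso isomer as a separable by-product that collects most of the mismatched events.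

Step 13
Reactants: 19 bis{2-(benzyloxy)-4-[(3R)-7-(benzyloxy)chroman-3-yl]-3-methoxyphenyl} ether
Product: 20 bis{2-hydroxy-4-[(3R)-7-hydroxychroman-3-yl]-3-methoxyphenyl} ether (target)
Conditions: H2 (1 atm), 10% Pd/C, THF/MeOH, 20 °C
Reagents that add atoms: none
Why: Hydrogenolysis of the four aryl benzyl ethers over palladium on carbon frees the phenols without touching the diaryl ether, the chroman C–O bonds or the C3 centres, which carry no acidic or labile substituent.

**Compound list**

1 | 2,3,4-trihydroxybenzaldehyde | O=Cc1ccc(O)c(O)c1O | starting material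
2 | 4-(allyloxy)-2,3-dihydroxybenzaldehyde | O=Cc1ccc(OCC=C)c(O)c1O | intermediate
3 | 4-(allyloxy)-3-(benzyloxy)-2-hydroxybenzaldehyde (formed as its sodium salt, not isolated) | O=Cc1ccc(OCC=C)c(OCc2ccccc2)c1O | intermediate
4 | 4-(allyloxy)-3-(benzyloxy)-2-methoxybenzaldehyde | O=Cc1ccc(OCC=C)c(OCc2ccccc2)c1OC | intermediate
5 | 3-(benzyloxy)-4-hydroxy-2-methoxybenzaldehyde | O=Cc1ccc(O)c(OCc2ccccc2)c1OC | intermediate
6 | 2-(benzyloxy)-4-formyl-3-methoxyphenyl trifluoromethanesulfonate | O=Cc1ccc(OS(=O)(=O)C(F)(F)F)c(OCc2ccccc2)c1OC | intermediate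
7 | 3-(benzyloxy)-2-methoxy-4-(4,4,5,5-tetramethyl-1,3,2-dioxaborolan-2-yl)benzaldehyde | O=Cc1ccc(B2OC(C)(C)C(C)(C)O2)c(OCc3ccccc3)c1OC | intermediate
8 | [2-(benzyloxy)-4-formyl-3-methoxyphenyl]boronic acid | O=Cc1ccc(B(O)O)c(OCc2ccccc2)c1OC | intermediate
9 | 4,4'-oxybis[3-(benzyloxy)-2-methoxybenzaldehyde] | O=Cc1ccc(Oc2ccc(C=O)c(OC)c2OCc3ccccc3)c(OCc4ccccc4)c1OC | intermediate
10 | bis[2-(benzyloxy)-3-methoxy-4-(2-methoxyethenyl)phenyl] ether, E/Z mixture | COC=Cc1ccc(Oc2ccc(C=COC)c(OC)c2OCc3ccccc3)c(OCc4ccccc4)c1OC | intermediate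
11 | bis[2-(benzyloxy)-3-methoxy-4-(2-oxoethyl)phenyl] ether | O=CCc1ccc(Oc2ccc(CC=O)c(OC)c2OCc3ccccc3)c(OCc4ccccc4)c1OC | intermediate
12 | bis[2-(benzyloxy)-4-(1-(dimethylamino)-3-oxopropan-2-yl)-3-methoxyphenyl] ether, diastereomer mixture (not isolated) | CN(C)CC(C=O)c1ccc(Oc2ccc(C(CN(C)C)C=O)c(OC)c2OCc3ccccc3)c(OCc4ccccc4)c1OC | intermediate
13 | bis[2-(benzyloxy)-3-methoxy-4-(3-oxoprop-1-en-2-yl)phenyl] ether, the bis(2-arylacrolein) | C=C(C=O)c1ccc(Oc2ccc(C(=C)C=O)c(OC)c2OCc3ccccc3)c(OCc4ccccc4)c1OC | intermediate
14 | 3-(benzyloxy)phenol | Oc1cccc(OCc2ccccc2)c1 | starting material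
15 | 3-(benzyloxy)phenyl hydrogen phenylboronate (not isolated) | OB(Oc1cccc(OCc2ccccc2)c1)c1ccccc1 | intermediate
16 | bis[2-(benzyloxy)-4-(1-(7-(benzyloxy)-2-phenyl-4H-1,3,2-benzodioxaborin-4-yl)vinyl)-3-methoxyphenyl] ether, diastereomer mixture (not isolated) | C=C(C1OB(c2ccccc2)Oc2cc(OCc3ccccc3)ccc12)c1ccc(Oc2ccc(C(=C)C3OB(c4ccccc4)Oc4cc(OCc5ccccc5)ccc34)c(OC)c2OCc2ccccc2)c(OCc2ccccc2)c1OC | intermediate
17 | bis[2-(benzyloxy)-4-(3-(4-(benzyloxy)-6-oxocyclohexa-2,4-dien-1-ylidene)prop-1-en-2-yl)-3-methoxyphenyl] ether, the bis(o-quinone methide) (not isolated) | C=C(C=C1C=CC(OCc2ccccc2)=CC1=O)c1ccc(Oc2ccc(C(=C)C=C3C=CC(OCc4ccccc4)=CC3=O)c(OC)c2OCc2ccccc2)c(OCc2ccccc2)c1OC | intermediate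
18 | bis[2-(benzyloxy)-4-(7-(benzyloxy)-2H-chromen-3-yl)-3-methoxyphenyl] ether, the bis(isoflav-3-ene) | COc1c(C2=Cc3ccc(OCc4ccccc4)cc3OC2)ccc(Oc5ccc(C6=Cc7ccc(OCc8ccccc8)cc7OC6)c(OC)c5OCc9ccccc9)c1OCc1ccccc1 | intermediate
19 | bis{2-(benzyloxy)-4-[(3R)-7-(benzyloxy)chroman-3-yl]-3-methoxyphenyl} ether | COc1c([C@@H]2COc3cc(OCc4ccccc4)ccc3C2)ccc(Oc2ccc([C@@H]3COc4cc(OCc5ccccc5)ccc4C3)c(OC)c2OCc2ccccc2)c1OCc1ccccc1 | intermediate
20 | bis{2-hydroxy-4-[(3R)-7-hydroxychroman-3-yl]-3-methoxyphenyl} ether | COc1c([C@@H]2COc3cc(O)ccc3C2)ccc(Oc2ccc([C@@H]3COc4cc(O)ccc4C3)c(OC)c2O)c1O | target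

**Step count and risks**

Total steps: 13. Longest linear sequence: 13 steps (1 to 20; compound 5 is used twice, as the phenol in step 7 and as the source of boronic acid 8).

Steps most likely to fail:

Step 11. The two enal units may dimerise or polymerise at reflux faster than the boron template captures them, carbon attack may leak to the CH2 terminus, or only one arm may annulate. Fallback: it sets out from 13 and inverts the order of bond formation, using only known reactions. Luche reduction (NaBH4, CeCl3·7H2O, MeOH, 0 °C) should give bis[2-(benzyloxy)-4-(3-hydroxyprop-1-en-2-yl)-3-methoxyphenyl] ether F1. Mitsunobu etherification (PPh3, DIAD, THF) with 5-(benzyloxy)-2-vinylphenol F2 forms both O1–C2 bonds and gives the tetraene bis[2-(benzyloxy)-4-(3-(5-(benzyloxy)-2-vinylphenoxy)prop-1-en-2-yl)-3-methoxyphenyl] ether F3. F2 comes from commercial 4-(benzyloxy)-2-hydroxybenzaldehyde, O=Cc1ccc(OCc2ccccc2)cc1O, by Wittig methylenation with Ph3P=CH2. Ring-closing metathesis of F3 with the second-generation Grubbs catalyst RuCl2(=CHPh)(H2IMes)(PCy3) in dilute toluene at 80 °C closes both C3=C4 bonds and returns to the route at 18.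

Step 7. Transmetalation and C–O bond formation may be slow with a weakly nucleophilic para-formyl phenoxide and an ortho-substituted, electron-poor boronic acid, so protodeboronation could outrun coupling. Fallback: it sets out from 5 and 6 and joins them directly by palladium-catalysed C–O cross-coupling (Pd(OAc)2, 2-di-tert-butylphosphino-2',4',6'-triisopropylbiphenyl, K3PO4, toluene, 100 °C), returning at 9. Triflyl transfer from 6 to the phenoxide of 5 only regenerates the same two partners, so this usual side reaction does no harm here.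

Step 12. Facial discrimination may be poor because the ortho-methoxy group twists ring B out of the alkene plane, and the second alkene may be reduced incompletely. Fallback: it sets out from 18 and gives up catalyst control. Hydrogenation over 10% Pd/C (H2, THF/MeOH) reduces both alkenes and removes all benzyl groups to give the stereoisomer mixture of bis[2-hydroxy-4-(7-hydroxychroman-3-yl)-3-methoxyphenyl] ether F4 (racemic pair plus meso). The meso isomer is removed by chromatography and the (R,R)-enantiomer is separated by preparative HPLC on a cellulose tris(3,5-dimethylphenylcarbamate) phase, which returns at 20.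

Further compounds

F1 | step 11 | bis[2-(benzyloxy)-4-(3-hydroxyprop-1-en-2-yl)-3-methoxyphenyl] ether | C=C(CO)c1ccc(Oc2ccc(C(=C)CO)c(OC)c2OCc3ccccc3)c(OCc4ccccc4)c1OC
F2 | step 11 | 5-(benzyloxy)-2-vinylphenol | C=Cc1ccc(OCc2ccccc2)cc1O
F3 | step 11 | bis[2-(benzyloxy)-4-(3-(5-(benzyloxy)-2-vinylphenoxy)prop-1-en-2-yl)-3-methoxyphenyl] ether | C=C(COc1cc(OCc2ccccc2)ccc1C=C)c1ccc(Oc2ccc(C(=C)COc3cc(OCc4ccccc4)ccc3C=C)c(OC)c2OCc2ccccc2)c(OCc2ccccc2)c1OC
F0 | step 7 | none | none
F4 | step 12 | bis[2-hydroxy-4-(7-hydroxychroman-3-yl)-3-methoxyphenyl] ether, mixture of stereoisomers | COc1c(C2COc3cc(O)ccc3C2)ccc(Oc2ccc(C3COc4cc(O)ccc4C3)c(OC)c2O)c1O
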